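**Assumptions.** Gardenin C is a planar, achiral flavone with no stereocentres, so "single enantiomer" is taken to mean the compound as drawn and no stereocontrol is needed. 3-Hydroxy-4,5-dimethoxybenzaldehyde is taken as a purchasable starting material. The route is a paper design and has not been run.

## Retrosynthetic overview

1. The pyranone ring is the only ring formed, and it is formed last, by a three-component Pd-catalysed carbonylative Sonogashira/6-endo annulation: A-ring iodophenol + CO (becomes C4=O) + B-ring arylacetylene (becomes C2/C3).
2. The A-ring partner is the C2v-symmetric 2-iodo-4,5,6-trimethoxybenzene-1,3-diol. Either OH closes the ring and the other becomes the 5-OH, so there is no regiochemical question, no protecting group and no selective demethylation.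
3. The iodoresorcinol comes from 1,2,3-trimethoxybenzene by double bromination, double borylation/oxidation and iodination of the single remaining C–H.
4. The alkyne comes from 3-hydroxy-4,5-dimethoxybenzaldehyde by Ohira–Bestmann homologation, with the phenol left free.
5. Deliberately avoided: the usual Baker–Venkataraman or chalcone/oxidative-cyclisation route from a polyoxygenated 2-hydroxyacetophenone.

## Route

**Step 1**
Reactants: 1, 1,2,3-trimethoxybenzene
Product: 2, 1,5-dibromo-2,3,4-trimethoxybenzene
Conditions: NBS (2.1 equiv), MeCN, 0 °C → rt, dark
Reagents that add atoms: N-bromosuccinimide, O=C1CCC(=O)N1Br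
Why: Electrophilic aromatic bromination; the first Br enters C4, and the second goes to C6 (ortho and para to the two outer OMe groups) and not C5, which is activated only by the twisted, weakly donating central OMe.

**Step 2**
Reactants: 2, 1,5-dibromo-2,3,4-trimethoxybenzene
Product: 3, 2,2'-(4,5,6-trimethoxy-1,3-phenylene)bis(4,4,5,5-tetramethyl-1,3,2-dioxaborolane)
Conditions: B2pin2 (2.6 equiv), Pd(dppf)Cl2 (5 mol %), KOAc (6 equiv), dioxane, 90 °C
Reagents that add atoms: bis(pinacolato)diboron, CC1(C)OB(OC1(C)C)B1OC(C)(C)C(C)(C)O1
Why: Double Miyaura borylation; each C–Br has only one ortho substituent and ethers are inert, so both bromides should convert to Bpin.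

**Step 3**
Reactants: 3, the bis(pinacol boronate)
Product: 4, 4,5,6-trimethoxybenzene-1,3-diol
Conditions: 30% H2O2, aq. NaOH, THF, 0 °C, 30 min, under N2; then Na2S2O3, 1 M HCl (can be telescoped with Step 2)
Reagents that add atoms: hydrogen peroxide, OO
Why: Boronate oxidation (peroxide attack on boron, 1,2-aryl shift from B to O, hydrolysis) gives both phenols; a cold, short, oxygen-free treatment with reductive acidic work-up protects the electron-rich resorcinol.

**Step 4**
Reactants: 4, 4,5,6-trimethoxybenzene-1,3-diol
Product: 5, 2-iodo-4,5,6-trimethoxybenzene-1,3-diol
Conditions: I2 (1.0 equiv), NaHCO3, THF/H2O, 0 °C, dark; Na2S2O3 quench; use promptly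
Reagents that add atoms: iodine, II
Why: Electrophilic aromatic iodination under the standard 2-iodoresorcinol conditions; the ring has a single C–H, flanked by two OH groups, so only one product is possible.

**Step 5**
Reactants: 6, 3-hydroxy-4,5-dimethoxybenzaldehyde
Product: 7, 5-ethynyl-2,3-dimethoxyphenol
Conditions: dimethyl (1-diazo-2-oxopropyl)phosphonate (1.5 equiv), K2CO3 (3 equiv), MeOH, 0 °C → rt
Reagents that add atoms: Ohira–Bestmann reagent, COP(=O)(OC)C(=[N+]=[N-])C(C)=O (supplies the terminal alkyne carbon)
Why: Ohira–Bestmann (Seyferth–Gilbert) homologation; the phenoxide is meta to the aldehyde and not conjugated with it, so the free phenol is tolerated with extra base.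

**Step 6 (key step)**
Reactants: 5, 2-iodo-4,5,6-trimethoxybenzene-1,3-diol; 7, 5-ethynyl-2,3-dimethoxyphenol (1.3 equiv)
Product: 8, Gardenin C (5,3'-dihydroxy-6,7,8,4',5'-pentamethoxyflavone)
Conditions: PdCl2(dppf) (5 mol %), CO (10 bar), degassed Et2NH, 80–100 °C; 1 M HCl work-up
Reagents that add atoms: carbon monoxide, [C-]#[O+] (becomes C4=O)
Why: Pd-catalysed carbonylative Sonogashira annulation of an o-iodophenol with a terminal alkyne, here with every OH unprotected, which is an untested extension of the known reaction. Oxidative addition and fast CO insertion on the electron-rich aryl give an aroyl-Pd, which alkynylates to a 2,6-dihydroxyaryl ynone. Et2NH adds to the ynone to give a β-aminoenone, and phenol addition–elimination closes the ring 6-endo, giving the flavone and not the aurone. The two OH groups of 5 are homotopic, so one product results and the spectator OH becomes the chelated 5-OH.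

## Compound list

1 | 1,2,3-trimethoxybenzene | COc1cccc(OC)c1OC | starting material
2 | 1,5-dibromo-2,3,4-trimethoxybenzene | COc1c(Br)cc(Br)c(OC)c1OC | intermediate
3 | 2,2'-(4,5,6-trimethoxy-1,3-phenylene)bis(4,4,5,5-tetramethyl-1,3,2-dioxaborolane) | COc1c(B2OC(C)(C)C(C)(C)O2)cc(B2OC(C)(C)C(C)(C)O2)c(OC)c1OC | intermediate
4 | 4,5,6-trimethoxybenzene-1,3-diol | Oc1cc(O)c(OC)c(OC)c1OC | intermediate
5 | 2-iodo-4,5,6-trimethoxybenzene-1,3-diol | Oc1c(I)c(O)c(OC)c(OC)c1OC | intermediate
6 | 3-hydroxy-4,5-dimethoxybenzaldehyde | O=Cc1cc(O)c(OC)c(OC)c1 | starting material
7 | 5-ethynyl-2,3-dimethoxyphenol | C#Cc1cc(O)c(OC)c(OC)c1 | intermediate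
8 | Gardenin C | COc1cc(-c2cc(=O)c3c(O)c(OC)c(OC)c(OC)c3o2)cc(O)c1OC | target

## Summary

Total steps: 6 (5 operations if Steps 2 and 3 are telescoped).
Longest linear sequence: 5 steps (1 → 2 → 3 → 4 → 5 → 8). The alkyne branch is 1 step before the convergent key step.

**Steps most likely to fail, with fallbacks**

1. **Step 6, carbonylative annulation.** Risks are Et2NH aminocarbonylation of the aroyl-Pd, reductive de-iodination, non-carbonylative coupling to a benzofuran, and interference from the three free phenols. Fallback: drop Pd/CO and make the ynone by organolithium acylation. Convert 4 to its bis-MOM ether, lithiate C2 between the two OMOM groups with n-BuLi, and acylate with the Weinreb amide of the MOM-protected 3-arylpropiolic acid. HCl/MeOH then removes the MOM groups and, with Et2NH, closes the flavone 6-endo.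

2. **Step 2, double borylation.** Risks are mono-borylation and protodebromination of the electron-rich, ortho-methoxy dibromide, and an oxidation-sensitive diol downstream. Fallback: abandon the symmetric diol. Make 2,3,4-trimethoxyphenol by Dakin oxidation of 2,3,4-trimethoxybenzaldehyde, ortho-iodinate it, and run the same carbonylative annulation to the 6,7,8-trimethoxyflavone with the B-ring OH protected as an ester. Install the 5-OH last by ketone-directed Ru(II)-catalysed C5–H hydroxylation ([RuCl2(p-cymene)]2, PhI(OCOCF3)2, TFA/TFAA), then cleave the ester.

3. **Step 4, iodination.** Risks are oxidation of the pentaoxygenated ring by I2 and light- or acid-induced loss of iodine from 5. Fallback: replace electrophilic iodination with an anionic one. Directed ortho-lithiation of the bis-MOM ether of 4 and an I2 quench give a stable protected iodide. Mild acid can release 5 just before Step 6, or the iodide can be exchanged to the aryllithium and sent directly into the ynone fallback above.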